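## Analysis of the target

Tauranin (20) joins a drimane-type trans-decalin (rings A and B) through the methylene C11 to a 2-hydroxy-1,4-benzoquinone (ring C', atoms C1'–C6') that carries a hydroxymethyl group (C7') on C4'. The three stereocentres C5, C10 and C9 are contiguous and all S: the ring fusion is trans, the methyl group on C10 is axial, and the C9 side chain is equatorial and lies next to the exocyclic C8=C12 methylene. This 1,1-disubstituted alkene is the delicate part of the terpene half, because acids and hydride-forming metals move it into the ring, and halogens, peracids and mercury salts add to it. The hydroxyquinone is acidic, redox-active and a Michael acceptor, and its primary alcohol is allylic, so ring C' can reach its final oxidation level only at the end. The difficulty is therefore not the stereochemistry, which a labdane from the chiral pool supplies, but building an oxygenated, tetrasubstituted six-membered ring on C11 under conditions the alkene survives. The route rests on the fact that C9–C11–C1'–C2'(O)–C3' is the CH2–CH2–C(=O)–CH3 end of the methyl ketone 2 derived from (+)-manool (1), whose decalin already holds C5, C9, C10 and C8=C12 as required. The missing atoms C4' (with C7'), C5' and C6' come from a two-carbon aldehyde (3) and a malonate (8). The resorcinol 19 that results has a local mirror plane through C1' and C4', so oxidation para to either hydroxyl gives the same quinone.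

## Retrosynthetic reasoning

20 ⇒ 19. The C3' carbonyl oxygen is removed first, because the hydroxyquinone tolerates none of the ring-forming chemistry. This leads back to the 2-alkyl-5-(hydroxymethyl)resorcinol 19. The forward step must oxidise one C–H para to a phenolic hydroxyl without touching C8=C12 or the primary alcohol. Since C3' and C5' of 19 are equivalent, no regiochemical choice arises.

19 ⇒ 18. The two free hydroxyls that matter are masked as silyl ethers, one on the C2' oxygen and one on the C7' oxygen. Both fall off in a single desilylation, so the protection costs one step in total.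

18 ⇒ 13 ⇒ 12. The aromatic ring is taken down by one oxidation level, by removing the C4'=C5' unsaturation, to the cyclohexane-1,3-dione 12. The forward dehydrogenation is the point where the alkene dictates the method: bromine, iodine, mercury salts and hot palladium on carbon are excluded. The dione is therefore fixed as the enol silyl ether 13, its α'-enolate is selenenylated, and the selenoxide eliminates at room temperature. The enol silyl group ends as the aryl silyl ether of 18.

12 ⇒ 10. A methoxycarbonyl group is put back on C5'. It is the trace of the malonate and is lost in the forward direction by saponification and decarboxylation.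

10 ⇒ 7 + 8. The ring is cut at C4'–C5' and C1'–C6'. This is the only pair of cuts that leaves C1', C2' and C3' as the intact ketone terminus of the labdane chain and turns the other three ring carbons into simple commercial pieces. The forward reaction is a conjugate addition of 8 to enone 7 followed by ring-closing acylation at C1'. It runs in base only, which the terpene half tolerates.

7 ⇒ 5 ⇒ 2 + 3. The C3'=C4' alkene is cut by a retro-aldol condensation. The forward reaction needs the kinetic (methyl) enolate of 2 so that C3', not C1', bonds to the aldehyde carbon of 3.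

2 ⇒ 1. The methyl ketone is the known degradation product of the vinyl carbinol side chain of 1. Two carbons (C14, C15) are excised and C13 becomes C2'. Nothing else in the molecule changes, so the absolute configuration of 20 is bought with 1.

## Alternatives that were turned down

Alternative 1: The decalin is disconnected at C4–C5 and C9–C10, back to the achiral (E,E)-farnesyl arene A1. In the forward key step a squalene–hopene cyclase (a terpene cyclase of class two) would protonate the terminal alkene, run the chair–chair cascade and end by proton loss from C12, giving A2.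
- For: one catalytic step would set both rings, all three stereocentres and the exocyclic alkene from a precursor made by a simple aryl–farnesyl coupling. No terpene from the chiral pool is needed, and on paper this is the shortest route.
- Against: the terminating event is decided by the active site, not by the substrate. Proton loss from C7 or C9 and capture of water at C8 are the usual competitors of C12 deprotonation, and a bulky dimethoxybenzyl end group has to be accepted by the enzyme. Afterwards at least one aryl methyl ether of A2 must be cleaved by hot thiolate or a Lewis acid in the presence of C8=C12 and a benzylic alcohol.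
- Comparison: Alternative 1 is stronger in step count and in building the stereochemistry catalytically. The chosen route instead takes C5, C9, C10 and C8=C12 ready-made from 1, so the alkene position and absolute configuration are never in question, and it uses only ordinary reagents.

Alternative 2: Ring C' is disconnected at C1'–C6' and C2'–C3'. The partners are the siloxyalkyne A4, made from (+)-sclareolide (A3) so that the lactone carbonyl carbon ends as an arene carbon, and the cyclobutenone A5. Heating opens A5 to a vinylketene, which adds to the electron-rich alkyne; a second ring opening and a 6π closure then give the resorcinol mono-silyl ether A6 (Danheiser benzannulation).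
- For: it is convergent and regiospecific, runs under neutral thermal conditions, and delivers the aromatic ring without a separate dehydrogenation. A6 is the same compound as 18, so the end game would be identical.
- Against: in A3, C8 is a lactone carbinol. The exocyclic alkene must be made by elimination, in which hydrogens on C7 and C9 compete with those on C12. The ynolate must be generated from a hindered ester next to C9, siloxyalkynes are labile, and A5 is not commercial and needs its own short synthesis.
- Comparison: Alternative 2 is equal in the end game and stronger in convergence and in sparing steps 6 and 7. The chosen strategy offers an alkene that is already in place, three commercial building blocks, and classical enolate chemistry instead of two high-energy partners.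

Alternative 3: Ring C' is disconnected at C5'–C6', with C1', C2', C3' and C6' taken from diisopropyl squarate (A7). Two successive carbanion additions would give the 4-hydroxy-4-alkenylcyclobutenone A8. Thermolysis opens it to a dienylketene whose ketene carbon closes onto the terminal alkene carbon, giving hydroquinone A9 (Moore rearrangement).
- For: the ring arrives with all four substituents placed unambiguously and at the hydroquinone level, so no late C–H oxidation is needed.
- Against: it needs a carbanion at C11 of the drimane unit. This is a homoallylic organometallic whose radical precursors can cyclise onto C8=C12, and whose halide must first be prepared in several steps. The two additions to A7 must be regiocontrolled, and the isopropyl vinylogous ester must be hydrolysed at the end in addition to the desilylation, with acid again a threat to the alkene.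
- Comparison: Alternative 3 is stronger in the certainty of the oxygenation pattern. The chosen strategy has the C11–C1' bond already present in 1, needs no organometallic at C11, and makes its own late oxidation unambiguous through the symmetry of 19.

Key step: step 4

## Remarks before the steps

- Dec stands for (1S,4aS,8aS)-5,5,8a-trimethyl-2-methylidenedecahydronaphthalen-1-yl; Dec-CH2 is the albicanyl group. Ring C' atoms are C1' (bearing C11) to C6', and C7' is the oxygenated methylene on C4'.
- Assumption: commercial (+)-manool is the (13R)-labda-8(17),14-dien-13-ol enantiomer of the normal labdane series shown as 1, so its C5, C9 and C10 configuration is that of 20.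
- Sodium salts formed by proton transfer in steps 4 and 5 are treated as ionised forms of the numbered compounds. Compounds 5, 6 and 9–17 are mixtures of isomers at centres that do not exist in 20 and converge on aromatisation.

## Route

Step 1
Reactants: 1 (+)-manool, (3R)-3-methyl-5-Dec-pent-1-en-3-ol
Product: 2 4-Dec-butan-2-one (14,15-dinorlabd-8(17)-en-13-one)
Conditions: KMnO4 (portionwise), acetone, 0 °C to rt
Reagents that add atoms: none
Why: Oxidative degradation of a tertiary vinyl carbinol to the methyl ketone by KMnO4 is a known reaction of labdane allylic alcohols; the hydroxyl-bearing vinyl group is cleaved faster than the hindered C8=C12 alkene when the oxidant is added in portions in the cold. Only C13 is touched and becomes the carbonyl carbon C2'; C5, C9 and C10 are not involved.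

Step 2
Reactants: 2 4-Dec-butan-2-one; 3 2-[(tert-butyldimethylsilyl)oxy]acetaldehyde
Product: 5 6-[(tert-butyldimethylsilyl)oxy]-5-hydroxy-1-Dec-hexan-3-one (both carbinol epimers), via lithium enolate of the methyl ketone 4 (not isolated)
Conditions: LiN(iPr)2, THF, −78 °C; then 3, −78 °C; NH4Cl (aq)
Reagents that add atoms: lithium diisopropylamide LiN(iPr)2, [Li]N(C(C)C)C(C)C (its lithium stands in 4 only)
Why: Kinetic deprotonation of a methyl ketone by LiN(iPr)2 at −78 °C occurs at the methyl group (C3'), and the preformed enolate adds to the aldehyde in a directed aldol reaction faster than the aldehyde enolises. The new carbinol centre forms as both epimers and is removed in step 3.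

Step 3
Reactants: 5 6-[(tert-butyldimethylsilyl)oxy]-5-hydroxy-1-Dec-hexan-3-one
Product: 7 (E)-6-[(tert-butyldimethylsilyl)oxy]-1-Dec-hex-4-en-3-one, via β-mesyloxy ketone 6 (not isolated)
Conditions: MsCl, Et3N, CH2Cl2, 0 °C to rt
Reagents that add atoms: methanesulfonyl chloride, CS(=O)(=O)Cl (its atoms stand in 6 only)
Why: Mesylation of the β-hydroxy ketone and E1cB elimination by the amine give the conjugated enone; the E isomer is the thermodynamically favoured product of this elimination. The conditions are basic and mild, so the silyl ether and C8=C12 are untouched.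

Step 4
Reactants: 7 (E)-6-[(tert-butyldimethylsilyl)oxy]-1-Dec-hex-4-en-3-one; 8 dimethyl malonate
Product: 10 methyl 6-{[(tert-butyldimethylsilyl)oxy]methyl}-2,4-dioxo-3-(Dec-methyl)cyclohexane-1-carboxylate (epimers and enol tautomers), via open-chain malonate Michael adduct 9 (not isolated)
Conditions: 8 (1.2 equiv), NaOMe (cat.), MeOH, 0 °C to rt; then NaOMe (1.2 equiv), reflux; AcOH, 0 °C
Reagents that add atoms: none
Why: NaOMe generates the anion of 8, which adds to C4' of enone 7 (Michael addition, new bond C4'–C5') to give 9 as its enolate. Proton exchange in MeOH moves the enolate from C3' to C1', and this carbon attacks one ester carbonyl (C6'), expels methoxide and forms C1'–C6' in a Dieckmann-type acylation. The closest known reaction is the Michael–Dieckmann condensation of enones with malonates to 4-alkoxycarbonylcyclohexane-1,3-diones, as in the dimedone synthesis. The ring closes by a 6-exo-trig acyl substitution; closure from C3', or attack of C5' on the ketone, would give four-membered rings, so ring size alone fixes the regiochemistry. Deprotonation of the product to the stabilised 1,3-dionate pulls the reversible Michael and Claisen equilibria over to 10. C4' and C5' (and C1' in the keto form) form without control, C5' settling trans to the C4' substituent by epimerisation; none is a stereocentre of 20 and all are erased in steps 5 to 7. The step needs conjugate rather than carbonyl addition and an untouched terpene half: the soft malonate anion and the reversibility of carbonyl addition secure the first, and the matched methoxide/methyl ester pair and a base-only medium secure the second. Running the addition stage with only catalytic methoxide limits deprotonation at C7' of 7.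

Step 5
Reactants: 10 methyl 6-{[(tert-butyldimethylsilyl)oxy]methyl}-2,4-dioxo-3-(Dec-methyl)cyclohexane-1-carboxylate
Product: 12 5-{[(tert-butyldimethylsilyl)oxy]methyl}-2-(Dec-methyl)cyclohexane-1,3-dione, via β-keto acid 11 (not isolated)
Conditions: NaOH (1 M aq), MeOH/THF, 60 °C; then HCl (1 M) to pH 4, 0 °C; 45 °C
Reagents that add atoms: sodium hydroxide, [Na+].[OH-] (its oxygen stands in the carboxyl group of 11 only)
Why: Saponification of the β-keto ester and decarboxylation of the β-keto acid on mild acidification is the standard second half of the malonate route to cyclohexane-1,3-diones. While hydroxide is present the dione is held as its enolate, which protects it against retro-Claisen opening, and the acid stage is kept near pH 4 so that the silyl ether and C8=C12 are spared.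

Step 6
Reactants: 12 5-{[(tert-butyldimethylsilyl)oxy]methyl}-2-(Dec-methyl)cyclohexane-1,3-dione
Product: 13 5-{[(tert-butyldimethylsilyl)oxy]methyl}-2-(Dec-methyl)-3-[(triisopropylsilyl)oxy]cyclohex-2-en-1-one (two epimers at the ring CH)
Conditions: iPr3SiOTf, Et3N, CH2Cl2, −78 to 0 °C
Reagents that add atoms: triisopropylsilyl trifluoromethanesulfonate, CC(C)[Si](OS(=O)(=O)C(F)(F)F)(C(C)C)C(C)C
Why: O-Silylation of a 2-alkylcyclohexane-1,3-dione with a silyl triflate and an amine base gives the vinylogous silyl ester. The two carbonyl groups of 12 are constitutionally equivalent, so either enol oxygen leads to the same constitution, and the two epimers converge in step 7.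

Step 7
Reactants: 13 5-{[(tert-butyldimethylsilyl)oxy]methyl}-2-(Dec-methyl)-3-[(triisopropylsilyl)oxy]cyclohex-2-en-1-one
Product: 18 5-{[(tert-butyldimethylsilyl)oxy]methyl}-2-(Dec-methyl)-3-[(triisopropylsilyl)oxy]phenol, via lithium dienolate 14 (not isolated), via C5' phenylselenide 15 (not isolated), via selenoxide 16 (not isolated), via 4H-cyclohexa-2,5-dienone 17 (not isolated)
Conditions: LiN(iPr)2, THF, −78 °C; PhSeBr, −78 °C; then H2O2 (30% aq), pyridine, CH2Cl2, 0 °C to rt
Reagents that add atoms: lithium diisopropylamide LiN(iPr)2, [Li]N(C(C)C)C(C)C (lithium in 14 only); phenylselenenyl bromide, Br[Se]c1ccccc1 (in 15 and 16 only); hydrogen peroxide, OO (oxygen in 16 only)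
Why: Kinetic α'-deprotonation of a 3-oxycyclohexenone, selenenylation of the enolate and selenoxide syn-elimination is the established dehydrogenation of vinylogous esters of cyclohexane-1,3-diones to resorcinol monoethers. The C5' selenoxide has a β-hydrogen only on C4', so the new double bond is endocyclic and dienone 17 tautomerises at once to the phenol. The enolate takes up PhSeBr at −78 °C far faster than C8=C12 does, and pyridine keeps the oxidation medium from epoxidising that alkene.

Step 8
Reactants: 18 5-{[(tert-butyldimethylsilyl)oxy]methyl}-2-(Dec-methyl)-3-[(triisopropylsilyl)oxy]phenol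
Product: 19 5-(hydroxymethyl)-2-(Dec-methyl)benzene-1,3-diol
Conditions: Bu4NF, AcOH, THF, 0 °C to rt, Ar
Reagents that add atoms: none
Why: Fluoride cleaves the aryl triisopropylsilyl ether and the primary tert-butyldimethylsilyl ether in one operation. AcOH buffering and exclusion of air protect the electron-rich resorcinol, and nothing in the terpene half reacts with fluoride.

Step 9
Reactants: 19 5-(hydroxymethyl)-2-(Dec-methyl)benzene-1,3-diol
Product: 20 tauranin, 3-hydroxy-5-(hydroxymethyl)-2-(Dec-methyl)cyclohexa-2,5-diene-1,4-dione
Conditions: (KSO3)2NO, KH2PO4 (aq), acetone/H2O, 0 °C to rt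
Reagents that add atoms: potassium nitrosodisulfonate (KSO3)2NO, [K+].[K+].[O]N(S(=O)(=O)[O-])S(=O)(=O)[O-] (gives the C3' oxygen)
Why: Teuber oxidation: the nitroxyl radical salt oxidises a phenol with a free para position to the para-quinone by hydrogen abstraction, radical coupling at the para carbon and loss of imidodisulfonate. In 19 the positions para to the two hydroxyls (C3' and C5') are equivalent, so a single 2-hydroxy-1,4-benzoquinone results, the other hydroxyl remaining on C2'. The reagent does not attack isolated alkenes, and phenol oxidation is much faster than oxidation of the primary alcohol.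

## Compound list

1 | (+)-manool, (3R)-3-methyl-5-[(1S,4aS,8aS)-5,5,8a-trimethyl-2-methylidenedecahydronaphthalen-1-yl]pent-1-en-3-ol | C=C1CC[C@H]2C(C)(C)CCC[C@]2(C)[C@H]1CC[C@@](C)(O)C=C | starting material
2 | 4-[(1S,4aS,8aS)-5,5,8a-trimethyl-2-methylidenedecahydronaphthalen-1-yl]butan-2-one | C=C1CC[C@H]2C(C)(C)CCC[C@]2(C)[C@H]1CCC(C)=O | intermediate
3 | 2-[(tert-butyldimethylsilyl)oxy]acetaldehyde | O=CCO[Si](C)(C)C(C)(C)C | starting material
4 | lithium 4-Dec-but-1-en-2-olate (kinetic enolate of 2) | C=C1CC[C@H]2C(C)(C)CCC[C@]2(C)[C@H]1CCC(=C)O[Li] | intermediate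
5 | 6-[(tert-butyldimethylsilyl)oxy]-5-hydroxy-1-Dec-hexan-3-one (both C5 epimers) | C=C1CC[C@H]2C(C)(C)CCC[C@]2(C)[C@H]1CCC(=O)CC(O)CO[Si](C)(C)C(C)(C)C | intermediate
6 | 1-[(tert-butyldimethylsilyl)oxy]-4-oxo-6-Dec-hexan-2-yl methanesulfonate | C=C1CC[C@H]2C(C)(C)CCC[C@]2(C)[C@H]1CCC(=O)CC(OS(C)(=O)=O)CO[Si](C)(C)C(C)(C)C | intermediate
7 | (E)-6-[(tert-butyldimethylsilyl)oxy]-1-Dec-hex-4-en-3-one | C=C1CC[C@H]2C(C)(C)CCC[C@]2(C)[C@H]1CCC(=O)/C=C/CO[Si](C)(C)C(C)(C)C | intermediate
8 | dimethyl malonate | COC(=O)CC(=O)OC | starting material
9 | dimethyl 2-{1-[(tert-butyldimethylsilyl)oxy]-4-oxo-6-Dec-hexan-2-yl}propanedioate | C=C1CC[C@H]2C(C)(C)CCC[C@]2(C)[C@H]1CCC(=O)CC(CO[Si](C)(C)C(C)(C)C)C(C(=O)OC)C(=O)OC | intermediate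
10 | methyl 6-{[(tert-butyldimethylsilyl)oxy]methyl}-2,4-dioxo-3-(Dec-methyl)cyclohexane-1-carboxylate | C=C1CC[C@H]2C(C)(C)CCC[C@]2(C)[C@H]1CC1C(=O)CC(CO[Si](C)(C)C(C)(C)C)C(C(=O)OC)C1=O | intermediate
11 | 6-{[(tert-butyldimethylsilyl)oxy]methyl}-2,4-dioxo-3-(Dec-methyl)cyclohexane-1-carboxylic acid | C=C1CC[C@H]2C(C)(C)CCC[C@]2(C)[C@H]1CC1C(=O)CC(CO[Si](C)(C)C(C)(C)C)C(C(=O)O)C1=O | intermediate
12 | 5-{[(tert-butyldimethylsilyl)oxy]methyl}-2-(Dec-methyl)cyclohexane-1,3-dione | C=C1CC[C@H]2C(C)(C)CCC[C@]2(C)[C@H]1CC1C(=O)CC(CO[Si](C)(C)C(C)(C)C)CC1=O | intermediate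
13 | 5-{[(tert-butyldimethylsilyl)oxy]methyl}-2-(Dec-methyl)-3-[(triisopropylsilyl)oxy]cyclohex-2-en-1-one | C=C1CC[C@H]2C(C)(C)CCC[C@]2(C)[C@H]1CC1=C(O[Si](C(C)C)(C(C)C)C(C)C)CC(CO[Si](C)(C)C(C)(C)C)CC1=O | intermediate
14 | lithium 3-{[(tert-butyldimethylsilyl)oxy]methyl}-6-(Dec-methyl)-5-[(triisopropylsilyl)oxy]cyclohexa-1,5-dien-1-olate | C=C1CC[C@H]2C(C)(C)CCC[C@]2(C)[C@H]1CC1=C(O[Si](C(C)C)(C(C)C)C(C)C)CC(CO[Si](C)(C)C(C)(C)C)C=C1O[Li] | intermediate
15 | 5-{[(tert-butyldimethylsilyl)oxy]methyl}-2-(Dec-methyl)-6-(phenylselanyl)-3-[(triisopropylsilyl)oxy]cyclohex-2-en-1-one | C=C1CC[C@H]2C(C)(C)CCC[C@]2(C)[C@H]1CC1=C(O[Si](C(C)C)(C(C)C)C(C)C)CC(CO[Si](C)(C)C(C)(C)C)C([Se]c2ccccc2)C1=O | intermediate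
16 | 6-(benzeneseleninyl)-5-{[(tert-butyldimethylsilyl)oxy]methyl}-2-(Dec-methyl)-3-[(triisopropylsilyl)oxy]cyclohex-2-en-1-one | C=C1CC[C@H]2C(C)(C)CCC[C@]2(C)[C@H]1CC1=C(O[Si](C(C)C)(C(C)C)C(C)C)CC(CO[Si](C)(C)C(C)(C)C)C([Se](=O)c2ccccc2)C1=O | intermediate
17 | 5-{[(tert-butyldimethylsilyl)oxy]methyl}-2-(Dec-methyl)-3-[(triisopropylsilyl)oxy]cyclohexa-2,5-dien-1-one | C=C1CC[C@H]2C(C)(C)CCC[C@]2(C)[C@H]1CC1=C(O[Si](C(C)C)(C(C)C)C(C)C)CC(CO[Si](C)(C)C(C)(C)C)=CC1=O | intermediate
18 | 5-{[(tert-butyldimethylsilyl)oxy]methyl}-2-(Dec-methyl)-3-[(triisopropylsilyl)oxy]phenol | C=C1CC[C@H]2C(C)(C)CCC[C@]2(C)[C@H]1Cc1c(O)cc(CO[Si](C)(C)C(C)(C)C)cc1O[Si](C(C)C)(C(C)C)C(C)C | intermediate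
19 | 5-(hydroxymethyl)-2-(Dec-methyl)benzene-1,3-diol | C=C1CC[C@H]2C(C)(C)CCC[C@]2(C)[C@H]1Cc1c(O)cc(CO)cc1O | intermediate
20 | tauranin, 3-hydroxy-5-(hydroxymethyl)-2-{[(1S,4aS,8aS)-5,5,8a-trimethyl-2-methylidenedecahydronaphthalen-1-yl]methyl}cyclohexa-2,5-diene-1,4-dione | C=C1CC[C@H]2C(C)(C)CCC[C@]2(C)[C@H]1CC1=C(O)C(=O)C(CO)=CC1=O | target

## Step count and risk

Total: 9 steps. Longest linear sequence: 9 steps (1 to 20); 3 and 8 are purchased and enter at steps 2 and 4.

Step 4 (key step). The most likely failure is loss of enone 7 before the malonate has added. Methoxide can deprotonate C7' and shift the alkene towards the silyloxy group, after which the resulting enol silyl ether is cleaved and the material condenses with itself. Slow closure at C1' would in addition leave the open adduct to revert by retro-Michael reaction. Fallback: the two bonds are made in separate operations with no basic Michael stage, setting out from 7. Mukaiyama–Michael addition of 1-(tert-butyldimethylsilyloxy)-1-methoxyethene, promoted by catalytic Sc(OTf)3 in CH2Cl2 at −78 °C, should give methyl 5-[(tert-butyldimethylsilyl)oxy]-3-{[(tert-butyldimethylsilyl)oxy]methyl}-7-Dec-hept-4-enoate F1. NaOMe in MeOH at reflux then cleaves the enol silyl ether, equilibrates the enolate to C1' and closes the ring by the same Dieckmann acylation. This gives the dione directly and comes back to the route at 12, replacing steps 4 and 5.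

Step 7. Several things can go wrong: electrophilic selenium may add to C8=C12 if enolate formation is incomplete; proton exchange between enolate and selenide may lead to double selenenylation; peroxyseleninic acid may epoxidise the alkene during the oxidation; and the vinylogous silyl ester may hydrolyse in the aqueous oxidant. Fallback without selenium or peroxide, setting out from 13: LiN(iPr)2 then Me3SiCl in THF at −78 °C should give the dienol ether 6-{[(tert-butyldimethylsilyl)oxy]methyl}-3-(Dec-methyl)-4-[(triisopropylsilyl)oxy]-2-[(trimethylsilyl)oxy]cyclohexa-1,3-diene F2. Pd(OAc)2 (divalent palladium) in MeCN at rt (Saegusa–Ito oxidation) removes the trimethylsilyl group, dehydrogenates C4'–C5' through 17 and comes back to the route at 18.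

Step 9. The quinone as it forms may couple with unreacted resorcinol, oxidation may go on past the hydroxyquinone, and attack ortho to a hydroxyl would give an ortho-quinone. The free triol is also the most air-sensitive compound of the route. Fallback: oxidise before deprotection, setting out from 18, in which only one phenol is free and the primary alcohol is masked. O2 with catalytic Co(salen) (divalent cobalt) in DMF should oxidise para to the free hydroxyl and give 5-{[(tert-butyldimethylsilyl)oxy]methyl}-2-(Dec-methyl)-3-[(triisopropylsilyl)oxy]cyclohexa-2,5-diene-1,4-dione F3. Et3N·3HF in MeCN then removes both silyl groups and comes back at 20, replacing steps 8 and 9.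

Step 5. Hot hydroxide may cleave the primary silyl ether or open the dione by retro-Claisen reaction. At the acid stage, a pH mild enough for the silyl ether and the alkene may leave decarboxylation incomplete. Fallback: a neutral ester removal, setting out from 7. The conditions of step 4 with diallyl malonate and sodium allyloxide in allyl alcohol should give prop-2-en-1-yl 6-{[(tert-butyldimethylsilyl)oxy]methyl}-2,4-dioxo-3-(Dec-methyl)cyclohexane-1-carboxylate F4. Pd(PPh3)4 (zerovalent palladium) with HCO2H/Et3N in THF at rt removes the allyl group as propene, the acid decarboxylates at once, and the route is rejoined at 12.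

## Further compounds

F1 | step 4 | methyl 5-[(tert-butyldimethylsilyl)oxy]-3-{[(tert-butyldimethylsilyl)oxy]methyl}-7-Dec-hept-4-enoate | C=C1CC[C@H]2C(C)(C)CCC[C@]2(C)[C@H]1CCC(O[Si](C)(C)C(C)(C)C)=CC(CO[Si](C)(C)C(C)(C)C)CC(=O)OC
F2 | step 7 | 6-{[(tert-butyldimethylsilyl)oxy]methyl}-3-(Dec-methyl)-4-[(triisopropylsilyl)oxy]-2-[(trimethylsilyl)oxy]cyclohexa-1,3-diene | C=C1CC[C@H]2C(C)(C)CCC[C@]2(C)[C@H]1CC1=C(O[Si](C(C)C)(C(C)C)C(C)C)CC(CO[Si](C)(C)C(C)(C)C)C=C1O[Si](C)(C)C
F3 | step 9 | 5-{[(tert-butyldimethylsilyl)oxy]methyl}-2-(Dec-methyl)-3-[(triisopropylsilyl)oxy]cyclohexa-2,5-diene-1,4-dione | C=C1CC[C@H]2C(C)(C)CCC[C@]2(C)[C@H]1CC1=C(O[Si](C(C)C)(C(C)C)C(C)C)C(=O)C(CO[Si](C)(C)C(C)(C)C)=CC1=O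
F4 | step 5 | prop-2-en-1-yl 6-{[(tert-butyldimethylsilyl)oxy]methyl}-2,4-dioxo-3-(Dec-methyl)cyclohexane-1-carboxylate | C=C1CC[C@H]2C(C)(C)CCC[C@]2(C)[C@H]1CC1C(=O)CC(CO[Si](C)(C)C(C)(C)C)C(C(=O)OCC=C)C1=O
A1 | alternative 1 | (E,E)-4-farnesyl-3,5-dimethoxybenzyl alcohol | CC(C)=CCC/C(C)=C/CC/C(C)=C/Cc1c(OC)cc(CO)cc1OC
A2 | alternative 1 | 4-(Dec-methyl)-3,5-dimethoxybenzyl alcohol | C=C1CC[C@H]2C(C)(C)CCC[C@]2(C)[C@H]1Cc1c(OC)cc(CO)cc1OC
A3 | alternative 2 | (+)-sclareolide | CC1(C)CCC[C@@]2(C)[C@H]1CC[C@@]1(C)OC(=O)C[C@@H]12
A4 | alternative 2 | triisopropyl[(3-Dec-prop-1-yn-1-yl)oxy]silane | C=C1CC[C@H]2C(C)(C)CCC[C@]2(C)[C@H]1CC#CO[Si](C(C)C)(C(C)C)C(C)C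
A5 | alternative 2 | 3-{[(tert-butyldimethylsilyl)oxy]methyl}cyclobut-2-en-1-one | O=C1C=C(CO[Si](C)(C)C(C)(C)C)C1
A6 | alternative 2 | 5-{[(tert-butyldimethylsilyl)oxy]methyl}-2-(Dec-methyl)-3-[(triisopropylsilyl)oxy]phenol (identical with 18) | C=C1CC[C@H]2C(C)(C)CCC[C@]2(C)[C@H]1Cc1c(O)cc(CO[Si](C)(C)C(C)(C)C)cc1O[Si](C(C)C)(C(C)C)C(C)C
A7 | alternative 3 | diisopropyl squarate | CC(C)OC1=C(OC(C)C)C(=O)C1=O
A8 | alternative 3 | 4-{3-[(tert-butyldimethylsilyl)oxy]prop-1-en-2-yl}-4-hydroxy-2-(Dec-methyl)-3-isopropoxycyclobut-2-en-1-one | C=C1CC[C@H]2C(C)(C)CCC[C@]2(C)[C@H]1CC1=C(OC(C)C)C(O)(C(=C)CO[Si](C)(C)C(C)(C)C)C1=O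
A9 | alternative 3 | 5-{[(tert-butyldimethylsilyl)oxy]methyl}-2-(Dec-methyl)-3-isopropoxybenzene-1,4-diol | C=C1CC[C@H]2C(C)(C)CCC[C@]2(C)[C@H]1Cc1c(O)cc(CO[Si](C)(C)C(C)(C)C)c(O)c1OC(C)C
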